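**Retrosynthetic overview**
1. Numbering: C1 is the bridgehead beside C8 (CMe2), C2-C3-C4 is the bridge with the benzoyl enol on C3, C5 is the second bridgehead, C6 is CH2, C7 is CH-prenyl and C9 is the bridging ketone. The strategy rests on one feature: C6-C7-C8, with its prenyl and two methyls, is a protonated lavandulyl chain bound to C5 of acylphloroglucinol ring B (C1-C2-C3-C4-C5-C9). The C7 prenyl lies on the side of the C2-C4 bridge (7-endo, 7-epi-clusianone series).
2. Last disconnection: the C1 and C5 prenyls are carried as allyls and restored by cross-metathesis. A protonated prenyl on C5 (or C1) would have the same three-atom reach to C1 (or C3) and to the enol oxygens as the lavandulyl cation, so it would close rival six-membered rings.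
3. Key disconnection C1-C8: the tertiary C8 cation from the isopropenyl group is captured by enol carbon C1, which closes ring A (C1-C8-C7-C6-C5-C9) onto ring B.
4. C5-C6: alkylative dearomatisation of 3,5-diallyl-2,4,6-trihydroxybenzophenone with (R)-lavandulyl triflate. C7 comes from the chiral pool and C5 is secured by epimer separation. The arene comes from double C-allylation of 2,4,6-trihydroxybenzophenone.
5. Ring order: ring B is the dearomatised arene (step 3), and ring A is closed in step 4.

Key step: step 4

Assumption: (R)-lavandulol is bought in high enantiomeric purity, and every enolised tricarbonyl is drawn as one tautomer of a fast equilibrium (the target in the tautomer of the given structure).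

Step 1
Reactants: 1 2,4,6-trihydroxybenzophenone; 2 allyl bromide
Product: 3 3,5-diallyl-2,4,6-trihydroxybenzophenone
Conditions: 2 (2.1 equiv), KOH, H2O, 0 °C → rt
Reagents that add atoms: allyl bromide (2), C=CCBr
Why: C-alkylation of an ambident acylphloroglucinol phenolate: in water the phenolate oxygens are hydrogen-bonded, so the soft allylic bromide is taken at the two free ring carbons, the stoichiometry holds back gem-diallylation, and no stereocentre is formed.

Step 2
Reactants: 4 (R)-lavandulol
Product: 5 (R)-lavandulyl triflate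
Conditions: Tf2O, 2,6-lutidine, CH2Cl2, −78 °C; cold aqueous wash, used at once
Reagents that add atoms: triflic anhydride, O=S(=O)(OS(=O)(=O)C(F)(F)F)C(F)(F)F
Why: O-sulfonylation of a primary alcohol with a hindered pyridine base leaves the adjacent stereocentre (the later C7) untouched and gives the β-branched carbon the leaving group it needs for the next SN2 step; the product is kept cold because its two alkenes could assist ionisation.

Step 3
Reactants: 3 3,5-diallyl-2,4,6-trihydroxybenzophenone; 5 (R)-lavandulyl triflate
Product: 7 (6R)-2-benzoyl-3,5-dihydroxy-6-[(2S)-5-methyl-2-(prop-1-en-2-yl)hex-4-en-1-yl]-4,6-di(prop-2-en-1-yl)cyclohexa-2,4-dien-1-one, via trilithium phenolate 6 (not isolated)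
Conditions: LiN(SiMe3)2 (3.1 equiv), THF, 0 °C; then 5, 0 °C → rt; 1 M HCl quench; chromatography on acidified silica or preparative HPLC to separate the C5 epimers
Reagents that add atoms: LiN(SiMe3)2, [Li]N([Si](C)(C)C)[Si](C)(C)C (lithium of intermediate 6 only)
Why: Alkylative dearomatisation (SN2 C-alkylation of a lithium phenolate): tight lithium-oxygen pairing in THF steers the primary triflate to one of the two equivalent allyl-bearing ring carbons, which creates quaternary C5 and the C5-C6 bond, and because the remote C7 centre gives no facial bias both C5 epimers are expected and the (5R) epimer 7 is secured by separation.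

Step 4
Reactants: 7 (6R)-2-benzoyl-3,5-dihydroxy-6-[(2S)-lavandulyl]-4,6-diallylcyclohexa-2,4-dien-1-one
Product: 9 (1S,5R,7S)-3-[(Z)-hydroxy(phenyl)methylidene]-8,8-dimethyl-7-(3-methylbut-2-en-1-yl)-1,5-di(prop-2-en-1-yl)bicyclo[3.3.1]nonane-2,4,9-trione, via C8 tertiary cation 8 (not isolated)
Conditions: HCO2H (98%) with CH2Cl2 as co-solvent, 0 °C → rt
Reagents that add atoms: none
Why: Formic acid protonates the 1,1-disubstituted isopropenyl alkene in the Markovnikov sense to tertiary cation 8, enol carbon C1 of the C9(OH)=C1 unit attacks C8 and O9 gives up its proton, so the C1-C8 bond forms between two fully substituted carbons, ring A (C1-C8-C7-C6-C5-C9) closes and C9 becomes the bridging ketone; the closest known reaction type is the acid-mediated cation-enol cyclisation of dearomatised acylphloroglucinols to bicyclo[3.3.1]nonane-2,4,9-triones. The mode of closure is 6-(enolendo)-exo-trig, the enol double bond lying inside the new ring and the protonated C8=CH2 bond outside it. C1 is the only new stereocentre and is controlled by C5, because the three-atom tether C6-C7-C8 can reach C1 only across the ring B face that carries C6; with the (5R,7S) pair this places the C7 prenyl on the side of the C2-C4 bridge, so the closure should run through a boat-like ring A with H7 as flagpole over sp2 C9 in place of a chair with the prenyl axial over ring B. Selectivity among the alkenes is secured by substitution: the allyl groups on C1 and C5 could only give secondary cations and should stay unprotonated, whereas prenyl groups there would give tertiary cations with the same three-atom reach to C1, C3 and the enol oxygens, and the cation from the C7 prenyl reaches ring B only through eight-membered rings and should return by proton loss. Selectivity for C1 over C3 rests on C3 being the electron-poor centre of the hydrogen-bonded benzoyl chelate, and capture at O4 or O9 gives tertiary alkyl vinylogous esters that re-ionise in the acid, so the irreversible C-C closure should drain these equilibria.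

Step 5
Reactants: 9 diallyl bicyclic trione; 10 2-methyl-2-butene
Product: 11 (1S,5R,7S)-3-[(Z)-hydroxy(phenyl)methylidene]-8,8-dimethyl-1,5,7-tris(3-methylbut-2-en-1-yl)bicyclo[3.3.1]nonane-2,4,9-trione (target)
Conditions: 10 (large excess), second-generation Grubbs catalyst (H2IMes)(PCy3)Cl2Ru=CHPh (cat.), CH2Cl2, 40 °C, sealed tube
Reagents that add atoms: 2-methyl-2-butene (10), CC=C(C)C
Why: Olefin cross-metathesis of the two terminal alkenes with an excess of a trisubstituted partner exchanges =CH2 for =CMe2 with loss of propene; the C7 prenyl can only be returned as prenyl, the bridgehead allyls point away from each other so no ring closure is open, and no stereocentre is touched.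

**Compound list**
1 | 2,4,6-trihydroxybenzophenone | O=C(c1ccccc1)c1c(O)cc(O)cc1O | starting material
2 | allyl bromide | C=CCBr | starting material
3 | 3,5-diallyl-2,4,6-trihydroxybenzophenone | O=C(c1ccccc1)c1c(O)c(CC=C)c(O)c(CC=C)c1O | intermediate
4 | (R)-lavandulol, (2R)-5-methyl-2-(prop-1-en-2-yl)hex-4-en-1-ol | CC(C)=CC[C@H](C(C)=C)CO | starting material
5 | (R)-lavandulyl triflate | CC(C)=CC[C@H](C(C)=C)COS(=O)(=O)C(F)(F)F | intermediate
6 | trilithium phenolate of 3 | [Li+].[Li+].[Li+].[O-]c1c(CC=C)c([O-])c(C(=O)c2ccccc2)c([O-])c1CC=C | intermediate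
7 | (6R)-2-benzoyl-3,5-dihydroxy-6-[(2S)-5-methyl-2-(prop-1-en-2-yl)hex-4-en-1-yl]-4,6-di(prop-2-en-1-yl)cyclohexa-2,4-dien-1-one (ring C6 of this name is C5 of the overview) | CC(C)=CC[C@H](C(C)=C)C[C@@]1(CC=C)C(=O)C(C(=O)c2ccccc2)=C(O)C(CC=C)=C1O | intermediate
8 | C8 tertiary cation from 7 (configuration as in 7) | CC(C)=CC[C@H]([C+](C)C)C[C@@]1(CC=C)C(=O)C(C(=O)c2ccccc2)=C(O)C(CC=C)=C1O | intermediate
9 | (1S,5R,7S)-3-[(Z)-hydroxy(phenyl)methylidene]-8,8-dimethyl-7-(3-methylbut-2-en-1-yl)-1,5-di(prop-2-en-1-yl)bicyclo[3.3.1]nonane-2,4,9-trione (overview numbering, C7 prenyl endo) | CC(C)=CC[C@H]1C[C@@]2(CC=C)C(=O)/C(=C(/O)c3ccccc3)C(=O)[C@](CC=C)(C2=O)C1(C)C | intermediate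
10 | 2-methyl-2-butene | CC=C(C)C | starting material
11 | (1S,5R,7S)-3-[(Z)-hydroxy(phenyl)methylidene]-8,8-dimethyl-1,5,7-tris(3-methylbut-2-en-1-yl)bicyclo[3.3.1]nonane-2,4,9-trione (overview numbering, C7 prenyl endo) | CC(C)=CC[C@H]1C[C@@]2(CC=C(C)C)C(=O)/C(=C(/O)c3ccccc3)C(=O)[C@](CC=C(C)C)(C2=O)C1(C)C | target

Total step count: 5. Longest linear sequence: 4 steps (steps 1, 3, 4, 5 from 1, or steps 2, 3, 4, 5 from 4).

**Steps most likely to fail**

1. Step 4 (key step).
- What may go wrong: the boat-like closure is expected to be slow, and a long acid exposure opens three side processes.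
  - The C7 prenyl may be consumed, either by formate addition or by attack of its cation on the isopropenyl CH2 of the same 1,5-diene.
  - Cation 8 may lose H7 and be re-protonated, which would erode C7.
  - Capture at oxygen may persist.
- Fallback, setting out from 3 and returning at 11: the last trisubstituted alkene is taken out of the acid step, so that longer times or a stronger acid can be tolerated.
- Commercial (R)-4-benzyl-1,3-oxazolidin-2-one is N-acylated (n-BuLi, THF, −78 °C, 3-methylbut-2-enoyl chloride) to (R)-4-benzyl-3-(3-methylbut-2-enoyl)-1,3-oxazolidin-2-one F1.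
- Deconjugative Evans alkylation (NaN(SiMe3)2, THF, −78 °C, allyl iodide) at the α-carbon of the chelated dienolate, anti to the benzyl group, should give (R)-4-benzyl-3-[(2R)-2-(prop-1-en-2-yl)pent-4-enoyl]-1,3-oxazolidin-2-one F2.
- LiAlH4 (THF, 0 °C) should release (2R)-2-(prop-1-en-2-yl)pent-4-en-1-ol F3, and Tf2O with 2,6-lutidine converts it into (2R)-2-(prop-1-en-2-yl)pent-4-en-1-yl triflate F4.
- Alkylative dearomatisation of 3 with F4 under the conditions of step 3, with epimer separation, should give the triallyl dienone F5.
- Formic acid closure of F5, in which isopropenyl is now the only alkene that can be protonated, should give the triallyl bicyclic trione F6.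
- Threefold cross-metathesis of F6 with 10 under the conditions of step 5 gives 11.

2. Step 3.
- What may go wrong: part of the triflate is lost to alkylation at oxygen, the new C5 centre forms without facial selectivity, and tautomer-broadened bands may prevent a clean separation of the epimers at the dienone stage.
- Fallback, setting out from 3 and 5 and returning at 9: the separation is moved behind the ring closure.
- The unseparated mixture of 7 and the (6S) epimeric dienone F7 is submitted to the formic acid conditions. The epimer should close through a chair to the 7-exo bicyclic trione F8.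
- F8 is a rigid diastereomer of 9 with a different ring A shape, so the two bicycles should be separable by chromatography or crystallisation.
- The faster chair closure of the epimer can also serve as a kinetic handle, consuming it first and leaving 7 enriched.

3. Step 5.
- What may go wrong: the acidic triketone enol may bind the ruthenium carbene and shorten its lifetime, and exchange at the hindered C1 allyl beside C8 may stall part-way.
- Fallback, setting out from 9 and returning at 11: the enol is masked during the metathesis.
- O-Methylation at the less hindered O4 (TMSCHN2, i-Pr2NEt, MeCN/MeOH, 0 °C → rt) should give the diallyl 4-O-methyl enol ether F9.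
- Cross-metathesis of F9 with 10 as in step 5 should give the triprenyl 4-O-methyl enol ether F10.
- Nucleophilic demethylation of F10 (LiCl, DMSO, 120 °C, then acidic work-up) releases 11.

**Further compounds**
F1 | step 4 | (R)-4-benzyl-3-(3-methylbut-2-enoyl)-1,3-oxazolidin-2-one | CC(C)=CC(=O)N1[C@H](Cc2ccccc2)COC1=O
F2 | step 4 | (R)-4-benzyl-3-[(2R)-2-(prop-1-en-2-yl)pent-4-enoyl]-1,3-oxazolidin-2-one | C=CC[C@H](C(C)=C)C(=O)N1[C@H](Cc2ccccc2)COC1=O
F3 | step 4 | (2R)-2-(prop-1-en-2-yl)pent-4-en-1-ol | C=CC[C@H](C(C)=C)CO
F4 | step 4 | (2R)-2-(prop-1-en-2-yl)pent-4-en-1-yl triflate | C=CC[C@H](C(C)=C)COS(=O)(=O)C(F)(F)F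
F5 | step 4 | (6R)-2-benzoyl-3,5-dihydroxy-6-[(2S)-2-(prop-1-en-2-yl)pent-4-en-1-yl]-4,6-di(prop-2-en-1-yl)cyclohexa-2,4-dien-1-one | C=CC[C@H](C(C)=C)C[C@@]1(CC=C)C(=O)C(C(=O)c2ccccc2)=C(O)C(CC=C)=C1O
F6 | step 4 | (1S,5R,7S)-3-[(Z)-hydroxy(phenyl)methylidene]-8,8-dimethyl-1,5,7-tri(prop-2-en-1-yl)bicyclo[3.3.1]nonane-2,4,9-trione | C=CC[C@H]1C[C@@]2(CC=C)C(=O)/C(=C(/O)c3ccccc3)C(=O)[C@](CC=C)(C2=O)C1(C)C
F7 | step 3 | (6S)-2-benzoyl-3,5-dihydroxy-6-[(2S)-5-methyl-2-(prop-1-en-2-yl)hex-4-en-1-yl]-4,6-di(prop-2-en-1-yl)cyclohexa-2,4-dien-1-one | CC(C)=CC[C@H](C(C)=C)C[C@]1(CC=C)C(=O)C(C(=O)c2ccccc2)=C(O)C(CC=C)=C1O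
F8 | step 3 | (1R,5S,7S)-3-[(Z)-hydroxy(phenyl)methylidene]-8,8-dimethyl-7-(3-methylbut-2-en-1-yl)-1,5-di(prop-2-en-1-yl)bicyclo[3.3.1]nonane-2,4,9-trione (C7 prenyl exo) | CC(C)=CC[C@H]1C[C@]2(CC=C)C(=O)/C(=C(/O)c3ccccc3)C(=O)[C@@](CC=C)(C2=O)C1(C)C
F9 | step 5 | (1S,5S,7S)-3-benzoyl-4-methoxy-8,8-dimethyl-7-(3-methylbut-2-en-1-yl)-1,5-di(prop-2-en-1-yl)bicyclo[3.3.1]non-3-ene-2,9-dione (spatial arrangement as in 9) | CC(C)=CC[C@H]1C[C@@]2(CC=C)C(OC)=C(C(=O)c3ccccc3)C(=O)[C@](CC=C)(C2=O)C1(C)C
F10 | step 5 | (1S,5S,7S)-3-benzoyl-4-methoxy-8,8-dimethyl-1,5,7-tris(3-methylbut-2-en-1-yl)bicyclo[3.3.1]non-3-ene-2,9-dione (spatial arrangement as in 11) | CC(C)=CC[C@H]1C[C@@]2(CC=C(C)C)C(OC)=C(C(=O)c3ccccc3)C(=O)[C@](CC=C(C)C)(C2=O)C1(C)C
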